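**Retrosynthetic overview**

- Feature: in the lactone ring (O1, C2 carbonyl, C3, C4, C5) the carbons C2–C3–C4–C5 carry the trans benzyl arms (C7 on C3, C7' on C4). They map onto C1, C5, C4 and C3 of a trans-4,5-dibenzylcyclopent-2-enone whose C2 sits where O1 will be.
- Late disconnection: the O1–C2 and O1–C5 bonds come from excision of that enone α-carbon (dihydroxylation, periodate cleavage, reduction, lactonisation); the catechol is freed last by hydrogenolysis.
- Key disconnection: the C4–C5 bond (lactone numbering) is made by a silicon-directed Nazarov 4π-conrotatory closure of a β-silyl divinyl ketone under a chiral N-triflylphosphoramide.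
- The dienone comes from a Weinreb amide and (E)-2-(trimethylsilyl)vinyllithium; its trisubstituted E-alkene comes from a Wittig reaction of a benzylated stabilised ylide with the arylacetaldehyde made from 3,4-bis(benzyloxy)benzaldehyde.
- Ring order: temporary cyclopentenone (step 7), cleaved (step 8), γ-lactone closed (step 9).

Key step: step 7

The catalyst enantiomer favouring the conrotation that leads to (4S)-14 is chosen by trial.

**Route**

Step 1
Reactants: 1 3,4-bis(benzyloxy)benzaldehyde
Product: 2 1,2-bis(benzyloxy)-4-(2-methoxyvinyl)benzene (E/Z mixture)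
Conditions: Ph3P(CH2OMe)Cl, KOtBu, THF, 0 °C → rt
Reagents that add atoms: (methoxymethyl)triphenylphosphonium chloride, COC[P+](c1ccccc1)(c1ccccc1)c1ccccc1.[Cl-]
Why: Wittig methoxymethylenation of a non-enolisable aromatic aldehyde with the non-stabilised ylide should give the homologous enol ether, both alkene isomers of which lead to the same aldehyde, and the benzyl ethers are inert to the base.

Step 2
Reactants: 2 1,2-bis(benzyloxy)-4-(2-methoxyvinyl)benzene
Product: 3 2-[3,4-bis(benzyloxy)phenyl]acetaldehyde
Conditions: 2 M aq. HCl, THF, 50 °C; crude aldehyde used at once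
Reagents that add atoms: water, O
Why: Acid-catalysed enol ether hydrolysis (C-protonation, hydration of the oxocarbenium ion, loss of methanol) completes the one-carbon homologation without touching the aryl benzyl ethers, and immediate use avoids self-condensation of the arylacetaldehyde.

Step 3
Reactants: 4 ethyl (triphenylphosphoranylidene)acetate; 5 3,4-dimethoxybenzyl bromide
Product: 7 ethyl 3-(3,4-dimethoxyphenyl)-2-(triphenylphosphoranylidene)propanoate, via phosphonium bromide 6 (not isolated)
Conditions: CHCl3, reflux; then 1 M aq. NaOH, CH2Cl2, rt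
Reagents that add atoms: none
Why: C-alkylation of an ester-stabilised phosphorus ylide by a reactive benzylic bromide (SN2) should stop at the mono-benzylated phosphonium salt, which aqueous hydroxide deprotonates to the new stabilised ylide.

Step 4
Reactants: 7 ethyl 3-(3,4-dimethoxyphenyl)-2-(triphenylphosphoranylidene)propanoate; 3 2-[3,4-bis(benzyloxy)phenyl]acetaldehyde
Product: 8 ethyl (E)-4-[3,4-bis(benzyloxy)phenyl]-2-(3,4-dimethoxybenzyl)but-2-enoate
Conditions: CH2Cl2, rt → 40 °C
Reagents that add atoms: none
Why: Wittig olefination with an α-substituted stabilised ylide under neutral, salt-free conditions should give the E-trisubstituted enoate (ester trans to the new CH2Ar group), and the absence of base avoids enolisation of 3 and migration of the alkene into conjugation with the arene.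

Step 5
Reactants: 8 ethyl (E)-4-[3,4-bis(benzyloxy)phenyl]-2-(3,4-dimethoxybenzyl)but-2-enoate
Product: 9 (E)-4-[3,4-bis(benzyloxy)phenyl]-2-(3,4-dimethoxybenzyl)-N-methoxy-N-methylbut-2-enamide
Conditions: MeNH(OMe)·HCl, i-PrMgCl, THF, −20 → 0 °C
Reagents that add atoms: N,O-dimethylhydroxylamine hydrochloride, CNOC.Cl
Why: Direct aminolysis of the ester by the chloromagnesium amide (Weinreb amide synthesis) should proceed at low temperature, the α,β-disubstituted alkene resists conjugate addition, and the alkene geometry is not affected.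

Step 6
Reactants: 9 (E)-4-[3,4-bis(benzyloxy)phenyl]-2-(3,4-dimethoxybenzyl)-N-methoxy-N-methylbut-2-enamide; 10 (E)-(2-bromovinyl)trimethylsilane
Product: 12 (1E,4E)-6-[3,4-bis(benzyloxy)phenyl]-4-(3,4-dimethoxybenzyl)-1-(trimethylsilyl)hexa-1,4-dien-3-one, via (E)-[2-(trimethylsilyl)vinyl]lithium 11 (not isolated)
Conditions: 10, t-BuLi (2 equiv per 10), Et2O, −78 °C; then 9, THF, −78 → −40 °C; inverse quench into cold 1 M aq. HCl
Reagents that add atoms: none
Why: Bromine–lithium exchange retains the E geometry, acyl substitution on the Weinreb amide stops at the ketone because the chelated tetrahedral intermediate survives until the quench, and the acidic inverse quench protonates the released amine so that it cannot add to the enone.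

Step 7
Reactants: 12 (1E,4E)-6-[3,4-bis(benzyloxy)phenyl]-4-(3,4-dimethoxybenzyl)-1-(trimethylsilyl)hexa-1,4-dien-3-one
Product: 14 (4S,5R)-4-[3,4-bis(benzyloxy)benzyl]-5-(3,4-dimethoxybenzyl)cyclopent-2-en-1-one, via cyclopentadienol 13 (not isolated)
Conditions: 3,3'-bis(2,4,6-triisopropylphenyl)-BINOL N-triflylphosphoramide (10 mol%, using the enantiomer that gives (4S)-14), PhOH (1.1 equiv), CHCl3, 0 °C → rt
Reagents that add atoms: none
Why: O-protonation of 12 by the chiral N-triflylphosphoramide gives a hydroxypentadienyl cation paired with the chiral phosphoramide anion, and this cation closes the five-membered carbocycle by thermal conrotatory 4π-electrocyclisation, joining the silyl-bearing carbon to the carbon that carries the bis(benzyloxy)benzyl arm. The closest known reaction type is the silicon-directed Nazarov cyclisation of β-silyl divinyl ketones in its Brønsted-acid-catalysed enantioselective form. The sense of conrotation, and so the configuration at C4, is set by the hydrogen-bonded chiral counter-anion, while the silicon-bearing stereocentre formed at the same time is erased. The β-silicon effect makes the oxyallyl cation collapse by loss of the Me3Si group, which phenol takes up while returning the proton to the catalyst, so the ring alkene ends between the former silyl carbon and the unsubstituted α-carbon and not in the more substituted position. Dienol 13 is then protonated at C5, and under the acidic conditions this centre should equilibrate to the more stable trans (4S,5R) isomer. The step needs regiocontrol of the alkene (secured by silicon), trans ring substitution (thermodynamic) and enantiofacial control (catalyst), and the carbonyl ends next to the dimethoxybenzyl carbon because that arm is on the α-carbon of 12.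

Step 8
Reactants: 14 (4S,5R)-4-[3,4-bis(benzyloxy)benzyl]-5-(3,4-dimethoxybenzyl)cyclopent-2-en-1-one
Product: 16 (2R,3R)-3-[3,4-bis(benzyloxy)benzyl]-2-(3,4-dimethoxybenzyl)-4-oxobutanoic acid (in equilibrium with its γ-lactol), via cis-diol 15 (not isolated)
Conditions: OsO4 (cat.), NMO, acetone/H2O, rt; then NaIO4, rt; crude product reduced without delay
Reagents that add atoms: osmium tetroxide, O=[Os](=O)(=O)=O; N-methylmorpholine N-oxide, C[N+]1([O-])CCOCC1; water, O
Why: Upjohn syn-dihydroxylation of the enone C2=C3 bond (anti to the C4 benzyl group, configuration immaterial) followed by Malaprade periodate cleavage of both the diol and the α-ketol bonds should release C2 as formic acid, turn C1 into the carboxylic acid and C3 into the aldehyde, and leave the C4 and C5 stereocentres untouched under near-neutral conditions.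

Step 9
Reactants: 16 (2R,3R)-3-[3,4-bis(benzyloxy)benzyl]-2-(3,4-dimethoxybenzyl)-4-oxobutanoic acid
Product: 18 (3R,4R)-4-[3,4-bis(benzyloxy)benzyl]-3-(3,4-dimethoxybenzyl)dihydrofuran-2(3H)-one, via hydroxy acid 17 (not isolated)
Conditions: NaBH4, THF/MeOH, 0 °C; then 2 M aq. HCl, rt
Reagents that add atoms: none
Why: Borohydride reduces the aldehyde (through the open form of the lactol) but not the carboxylate, and acidification closes the γ-lactone by intramolecular esterification, so the former ketone carbon becomes the lactone carbonyl next to the dimethoxybenzyl carbon and no stereocentre is involved.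

Step 10
Reactants: 18 (3R,4R)-4-[3,4-bis(benzyloxy)benzyl]-3-(3,4-dimethoxybenzyl)dihydrofuran-2(3H)-one
Product: 19 (3R,4R)-4-(3,4-dihydroxybenzyl)-3-(3,4-dimethoxybenzyl)dihydrofuran-2(3H)-one
Conditions: H2 (1 atm), 10% Pd/C, EtOAc/MeOH, rt; filtration under argon
Reagents that add atoms: none
Why: Palladium-catalysed hydrogenolysis cleaves the two aryl benzyl ethers while the methyl ethers, the lactone and its non-benzylic C–O bond are inert, and the air-sensitive catechol is released only in the last step.

**Compound list**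

1 | 3,4-bis(benzyloxy)benzaldehyde | O=Cc1ccc(OCc2ccccc2)c(OCc2ccccc2)c1 | starting material
2 | 1,2-bis(benzyloxy)-4-(2-methoxyvinyl)benzene (E/Z mixture) | COC=Cc1ccc(OCc2ccccc2)c(OCc2ccccc2)c1 | intermediate
3 | 2-[3,4-bis(benzyloxy)phenyl]acetaldehyde | O=CCc1ccc(OCc2ccccc2)c(OCc2ccccc2)c1 | intermediate
4 | ethyl (triphenylphosphoranylidene)acetate | CCOC(=O)C=P(c1ccccc1)(c1ccccc1)c1ccccc1 | starting material
5 | 3,4-dimethoxybenzyl bromide | COc1ccc(CBr)cc1OC | starting material
6 | [1-ethoxy-3-(3,4-dimethoxyphenyl)-1-oxopropan-2-yl]triphenylphosphonium bromide (racemic) | CCOC(=O)C(Cc1ccc(OC)c(OC)c1)[P+](c1ccccc1)(c1ccccc1)c1ccccc1.[Br-] | intermediate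
7 | ethyl 3-(3,4-dimethoxyphenyl)-2-(triphenylphosphoranylidene)propanoate | CCOC(=O)C(Cc1ccc(OC)c(OC)c1)=P(c1ccccc1)(c1ccccc1)c1ccccc1 | intermediate
8 | ethyl (E)-4-[3,4-bis(benzyloxy)phenyl]-2-(3,4-dimethoxybenzyl)but-2-enoate | CCOC(=O)/C(Cc1ccc(OC)c(OC)c1)=C/Cc1ccc(OCc2ccccc2)c(OCc2ccccc2)c1 | intermediate
9 | (E)-4-[3,4-bis(benzyloxy)phenyl]-2-(3,4-dimethoxybenzyl)-N-methoxy-N-methylbut-2-enamide | CON(C)C(=O)/C(Cc1ccc(OC)c(OC)c1)=C/Cc1ccc(OCc2ccccc2)c(OCc2ccccc2)c1 | intermediate
10 | (E)-(2-bromovinyl)trimethylsilane | C[Si](C)(C)/C=C/Br | starting material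
11 | (E)-[2-(trimethylsilyl)vinyl]lithium | C[Si](C)(C)/C=C/[Li] | intermediate
12 | (1E,4E)-6-[3,4-bis(benzyloxy)phenyl]-4-(3,4-dimethoxybenzyl)-1-(trimethylsilyl)hexa-1,4-dien-3-one | C[Si](C)(C)/C=C/C(=O)/C(Cc1ccc(OC)c(OC)c1)=C/Cc1ccc(OCc2ccccc2)c(OCc2ccccc2)c1 | intermediate
13 | (S)-3-[3,4-bis(benzyloxy)benzyl]-2-(3,4-dimethoxybenzyl)cyclopenta-1,4-dien-1-ol | COc1ccc(CC2=C(O)C=C[C@@H]2Cc2ccc(OCc3ccccc3)c(OCc3ccccc3)c2)cc1OC | intermediate
14 | (4S,5R)-4-[3,4-bis(benzyloxy)benzyl]-5-(3,4-dimethoxybenzyl)cyclopent-2-en-1-one | COc1ccc(C[C@H]2C(=O)C=C[C@@H]2Cc2ccc(OCc3ccccc3)c(OCc3ccccc3)c2)cc1OC | intermediate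
15 | (2S,3S,4R,5R)-4-[3,4-bis(benzyloxy)benzyl]-5-(3,4-dimethoxybenzyl)-2,3-dihydroxycyclopentan-1-one (expected major diastereomer, diol anti to the C4 benzyl group) | COc1ccc(C[C@H]2C(=O)[C@@H](O)[C@@H](O)[C@@H]2Cc2ccc(OCc3ccccc3)c(OCc3ccccc3)c2)cc1OC | intermediate
16 | (2R,3R)-3-[3,4-bis(benzyloxy)benzyl]-2-(3,4-dimethoxybenzyl)-4-oxobutanoic acid | COc1ccc(C[C@@H](C(=O)O)[C@H](C=O)Cc2ccc(OCc3ccccc3)c(OCc3ccccc3)c2)cc1OC | intermediate
17 | (2R,3R)-3-[3,4-bis(benzyloxy)benzyl]-2-(3,4-dimethoxybenzyl)-4-hydroxybutanoic acid | COc1ccc(C[C@@H](C(=O)O)[C@H](CO)Cc2ccc(OCc3ccccc3)c(OCc3ccccc3)c2)cc1OC | intermediate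
18 | (3R,4R)-4-[3,4-bis(benzyloxy)benzyl]-3-(3,4-dimethoxybenzyl)dihydrofuran-2(3H)-one | COc1ccc(C[C@H]2C(=O)OC[C@@H]2Cc2ccc(OCc3ccccc3)c(OCc3ccccc3)c2)cc1OC | intermediate
19 | (3R,4R)-4-(3,4-dihydroxybenzyl)-3-(3,4-dimethoxybenzyl)dihydrofuran-2(3H)-one | COc1ccc(C[C@H]2C(=O)OC[C@@H]2Cc2ccc(O)c(O)c2)cc1OC | target

**Step count and risks**

Total step count: 10. Longest linear sequence: 9 steps (steps 1, 2 and 4 to 10, from 3,4-bis(benzyloxy)benzaldehyde); step 3 is a one-step side branch.

Steps most likely to fail:

Step 7. The acid may activate this unactivated dienone only slowly, and the chiral anion may discriminate poorly between the two senses of conrotation. If silyl transfer to phenol lags, the silylated catalyst can promote a racemic background cyclisation. The oxyallyl cation could also be intercepted by a pendant electron-rich arene before silicon is lost, and equilibration at C5 to the trans isomer may be incomplete. The fallback sets out from 12 and comes back at 14. Stoichiometric FeCl3 in CH2Cl2 at −50 → −10 °C, the classical silicon-directed Nazarov conditions, should give racemic trans-4-[3,4-bis(benzyloxy)benzyl]-5-(3,4-dimethoxybenzyl)cyclopent-2-en-1-one F1. Preparative chromatography on a chiral stationary phase (cellulose tris(3,5-dimethylphenylcarbamate)) would then supply the (4S,5R)-enantiomer 14, so absolute configuration would come from resolution and not from catalysis.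

Step 8. Osmylation of the electron-poor enone may be slow, the β-hydroxy ketone may eliminate to a diosphenol before cleavage, and the centre next to the new aldehyde may epimerise, which would erode diastereomeric purity once the lactone is formed. The fallback sets out from 14 and comes back at 16 and uses a nucleophilic oxidant in place of the electrophilic one. Weitz–Scheffer epoxidation (30% aq. H2O2, cat. NaOH, MeOH, 0 °C) should give (1S,3R,4R,5S)-4-[3,4-bis(benzyloxy)benzyl]-3-(3,4-dimethoxybenzyl)-6-oxabicyclo[3.1.0]hexan-2-one F2, with the oxirane anti to the C4 benzyl group. H5IO6 in aqueous THF would then open the oxirane and cleave the resulting ketol-diol to 16.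

Step 6. The vinyllithium may deprotonate the doubly activated γ-position of 9 instead of adding, the liberated N,O-dimethylhydroxylamine may add to the product enone during work-up, and the bromine–lithium exchange may be incomplete. The fallback sets out from 8 and comes back at 12, replacing acyl substitution by 1,2-addition to an aldehyde followed by oxidation. Reduction of 8 with i-Bu2AlH (CH2Cl2, −78 °C) should give (E)-4-[3,4-bis(benzyloxy)phenyl]-2-(3,4-dimethoxybenzyl)but-2-en-1-ol F3. Oxidation with MnO2 should give (E)-4-[3,4-bis(benzyloxy)phenyl]-2-(3,4-dimethoxybenzyl)but-2-enal F4. Addition of 11 at −78 °C should give (1E,4E)-6-[3,4-bis(benzyloxy)phenyl]-4-(3,4-dimethoxybenzyl)-1-(trimethylsilyl)hexa-1,4-dien-3-ol F5, and a second MnO2 (or Dess–Martin periodinane) oxidation should give 12.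

**Further compounds**

F1 | step 7 | racemic trans-4-[3,4-bis(benzyloxy)benzyl]-5-(3,4-dimethoxybenzyl)cyclopent-2-en-1-one (14 with its (4R,5S)-enantiomer) | COc1ccc(C[C@H]2C(=O)C=C[C@@H]2Cc2ccc(OCc3ccccc3)c(OCc3ccccc3)c2)cc1OC.COc1ccc(C[C@@H]2C(=O)C=C[C@H]2Cc2ccc(OCc3ccccc3)c(OCc3ccccc3)c2)cc1OC
F2 | step 8 | (1S,3R,4R,5S)-4-[3,4-bis(benzyloxy)benzyl]-3-(3,4-dimethoxybenzyl)-6-oxabicyclo[3.1.0]hexan-2-one | COc1ccc(C[C@H]2C(=O)[C@H]3O[C@H]3[C@@H]2Cc2ccc(OCc3ccccc3)c(OCc3ccccc3)c2)cc1OC
F3 | step 6 | (E)-4-[3,4-bis(benzyloxy)phenyl]-2-(3,4-dimethoxybenzyl)but-2-en-1-ol | OC/C(Cc1ccc(OC)c(OC)c1)=C/Cc1ccc(OCc2ccccc2)c(OCc2ccccc2)c1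
F4 | step 6 | (E)-4-[3,4-bis(benzyloxy)phenyl]-2-(3,4-dimethoxybenzyl)but-2-enal | O=C/C(Cc1ccc(OC)c(OC)c1)=C/Cc1ccc(OCc2ccccc2)c(OCc2ccccc2)c1
F5 | step 6 | (1E,4E)-6-[3,4-bis(benzyloxy)phenyl]-4-(3,4-dimethoxybenzyl)-1-(trimethylsilyl)hexa-1,4-dien-3-ol (racemic at C3) | C[Si](C)(C)/C=C/C(O)/C(Cc1ccc(OC)c(OC)c1)=C/Cc1ccc(OCc2ccccc2)c(OCc2ccccc2)c1
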